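**Plan**
- Retrosynthesis: the aryl ether C11–O is cut first (Mitsunobu), then ring B at C7–C8 and C9–C10 (Diels–Alder), then ring A at C1–C2 and C3–C4, which leaves acetaldehyde and 2,4-dimethylpent-1-en-3-one.
- Enabling feature: in ring A the carbinol C3 lies between the quaternary C4(CH3)2 and the C1–C2 ethano bridge. With C5 raised to a ketone, C3–C4–C5 is an aldol retron that cannot dehydrate (C4 has no hydrogen) and C2–C1–C10–C5 is a Michael retron.
- Forward: ring A arises first in one Michael/aldol operation. The C5 carbonyl helper is then spent as the enol triflate and 2-ethoxydiene, and ring B is closed by cycloaddition with an allenic ester that brings C8=C12, C9 and C11. The C6 ketone becomes the C6=C7 double bond and the coumarin is attached last.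
- Stereochemistry: C3 from a CBS reduction (reagent control); C10 and C9 from the Diels–Alder step (attack anti to the axial C4 methyl, exo ester); C5 from protonation trans to the C10 methyl.

Key step: step 2

Remark: drimane numbering is used for the decalin (ring carbons C1–C10, C11 = OCH2 on C9, C12 = exocyclic CH2 on C8). The target is (3R,5S,9R,10R), with 3-OH, the C10 methyl and C11 on one face and H-3, H-5 and H-9 on the other.

**Step 1**
Reactants: 1 N-methoxy-N,2-dimethylpropanamide; 2 isopropenylmagnesium bromide
Product: 3 2,4-dimethylpent-1-en-3-one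
Conditions: THF, 0 °C to rt; aq. NH4Cl
Reagents that add atoms: none
Why: Weinreb ketone synthesis, in which the chelated tetrahedral magnesium adduct should prevent both over-addition and conjugate addition to the enone, which appears only on work-up.

**Step 2**
Reactants: 3 2,4-dimethylpent-1-en-3-one; 4 acetaldehyde
Product: 6 rac-3-hydroxy-2,2,6-trimethylcyclohexan-1-one (cis/trans mixture), via 4,6-dimethyl-5-oxoheptanal 5 (not isolated)
Conditions: 4 (5 equiv, slow addition), (S)-2-[diphenyl(trimethylsilyloxy)methyl]pyrrolidine (10 mol%), 4-nitrophenol (20 mol%), 1,4-dioxane, 5 °C to rt; then DBU (0.3 equiv), same flask, rt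
Reagents that add atoms: none
Why: The secondary amine converts acetaldehyde into its enamine, whose C2 adds to C1 of the α-methylene ketone (bond C1–C2); after hydrolysis to 5 the base enolises the isopropyl ketone at C4, which attacks the aldehyde carbon C3 (bond C3–C4). The closest known reaction type is the Robinson-type annulation of an aldehyde enamine with a vinyl ketone (the 4,4-dimethylcyclohexenone synthesis), here arrested at the ketol because C4 becomes quaternary and has no hydrogen to lose. Ring A closes by a 6-(enolendo)-exo-trig aldol addition; every other enolate of 5 could only close a four-membered ring. The new stereocentres C3 and C10 form without control, which is accepted: C3 is reset in steps 3 and 4 and C10 becomes trigonal in step 6. The step needs cross- over self-condensation of acetaldehyde, which the bulky prolinol catalyst, the slow addition and the reactive 1,1-disubstituted enone acceptor should secure.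

**Step 3**
Reactants: 6 rac-3-hydroxy-2,2,6-trimethylcyclohexan-1-one
Product: 7 2,2,4-trimethylcyclohexane-1,3-dione
Conditions: IBX (1.5 equiv), DMSO, rt
Reagents that add atoms: none
Why: IBX oxidation of the secondary alcohol removes the uncontrolled C3 centre, and the product cannot enolise between the carbonyls because that carbon is quaternary.

**Step 4**
Reactants: 7 2,2,4-trimethylcyclohexane-1,3-dione
Product: 8 (3R)-3-hydroxy-2,2,6-trimethylcyclohexan-1-one (both C6 epimers)
Conditions: (S)-2-methyl-CBS-oxazaborolidine (20 mol%), catecholborane (1.2 equiv), toluene, −60 °C; MeOH, aq. NaOH wash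
Reagents that add atoms: none
Why: Corey–Bakshi–Shibata reduction of a 2,2-disubstituted cyclic 1,3-diketone, in which the carbonyl flanked by CH2 and the quaternary carbon is the better-differentiated and less hindered one; by the CBS model with the quaternary side as the large group the (S)-catalyst should set C3 as R.

**Step 5**
Reactants: 8 (3R)-3-hydroxy-2,2,6-trimethylcyclohexan-1-one
Product: 9 (3R)-3-(tert-butyldimethylsilyloxy)-2,2,6-trimethylcyclohexan-1-one (both C6 epimers)
Conditions: TBSOTf, 2,6-lutidine, CH2Cl2, 0 °C
Reagents that add atoms: tert-butyldimethylsilyl trifluoromethanesulfonate (CC(C)(C)[Si](C)(C)OS(=O)(=O)C(F)(F)F)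
Why: Silyl triflate protection is the standard way to silylate a hindered neopentyl-type secondary alcohol, and the ether should survive the bases, palladium steps and hydride that follow.

**Step 6**
Reactants: 9 (3R)-3-(tert-butyldimethylsilyloxy)-2,2,6-trimethylcyclohexan-1-one
Product: 10 (5R)-5-(tert-butyldimethylsilyloxy)-2,6,6-trimethylcyclohex-1-en-1-yl trifluoromethanesulfonate
Conditions: KN(SiMe3)2, THF, −78 to 0 °C; PhNTf2
Reagents that add atoms: N-phenylbis(trifluoromethanesulfonimide) (O=S(=O)(N(c1ccccc1)S(=O)(=O)C(F)(F)F)C(F)(F)F)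
Why: Enol triflate formation can occur only toward C10, the sole enolisable position, so a single tetrasubstituted triflate should result and the C10 epimers converge.

**Step 7**
Reactants: 10 (5R)-5-(tert-butyldimethylsilyloxy)-2,6,6-trimethylcyclohex-1-en-1-yl trifluoromethanesulfonate; 11 tributyl(1-ethoxyvinyl)stannane
Product: 12 tert-butyl{[(1R)-3-(1-ethoxyvinyl)-2,2,4-trimethylcyclohex-3-en-1-yl]oxy}dimethylsilane
Conditions: Pd2(dba)3 (2.5 mol%), AsPh3 (20 mol%), LiCl (3 equiv), NMP, 50 °C; work-up on Et3N-treated silica
Reagents that add atoms: none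
Why: Stille coupling of a hindered vinyl triflate with an α-alkoxyvinylstannane forms the C5–C6 bond and turns the former C5 carbonyl helper into an electron-rich 2-ethoxy-1,3-diene.

**Step 8**
Reactants: 12 tert-butyl{[(1R)-3-(1-ethoxyvinyl)-2,2,4-trimethylcyclohex-3-en-1-yl]oxy}dimethylsilane; 13 ethyl buta-2,3-dienoate
Product: 15 ethyl (3R,5S,9R,10R)-3-(tert-butyldimethylsilyloxy)-6-oxodrim-8(12)-en-11-oate, via enol ether cycloadduct 14 (not isolated)
Conditions: 13 (2.5 equiv), BHT (cat.), toluene, 100 °C, sealed tube; then 0.5 M aq. HCl, THF, 0 °C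
Reagents that add atoms: water (O)
Why: Diels–Alder reaction of the 2-alkoxydiene with the conjugated double bond of the allenic ester (C7 to the central allene carbon C8, C10 to C9) should close ring B with the quaternary C10 and the exocyclic C8=C12, attack coming anti to the pseudoaxial C4 methyl (silyloxy group pseudoequatorial) with the ester exo, away from the crowded C5/C6 region; cold acid then hydrolyses the enol ether with protonation of C5 opposite the C10 methyl, giving the trans-fused ketone.

**Step 9**
Reactants: 15 ethyl (3R,5S,9R,10R)-3-(tert-butyldimethylsilyloxy)-6-oxodrim-8(12)-en-11-oate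
Product: 16 ethyl (3R,5S,9R,10R)-3-(tert-butyldimethylsilyloxy)-6-(trifluoromethanesulfonyloxy)drima-6,8(12)-dien-11-oate
Conditions: KN(SiMe3)2 (1.05 equiv), THF, −78 °C; PhNTf2
Reagents that add atoms: N-phenylbis(trifluoromethanesulfonimide) (O=S(=O)(N(c1ccccc1)S(=O)(=O)C(F)(F)F)C(F)(F)F)
Why: Kinetic enolisation should take the C7 hydrogen, which is both α to the ketone and allylic and less hindered than the tertiary C5–H or the ester α-hydrogen, and O-triflation of the dienolate fixes the C6=C7–C8=C12 diene.

**Step 10**
Reactants: 16 ethyl (3R,5S,9R,10R)-3-(tert-butyldimethylsilyloxy)-6-(trifluoromethanesulfonyloxy)drima-6,8(12)-dien-11-oate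
Product: 17 ethyl (3R,5S,9R,10R)-3-(tert-butyldimethylsilyloxy)drima-6,8(12)-dien-11-oate
Conditions: Pd(OAc)2 (5 mol%), PPh3 (10 mol%), HCO2H (2 equiv), n-Bu3N (3 equiv), DMF, 60 °C
Reagents that add atoms: none
Why: Palladium-catalysed formate reduction of an enol triflate replaces C–OTf by C–H without moving the diene or touching the stereocentres, which removes the last trace of the C6 oxygen.

**Step 11**
Reactants: 17 ethyl (3R,5S,9R,10R)-3-(tert-butyldimethylsilyloxy)drima-6,8(12)-dien-11-oate
Product: 18 (3R,5S,9R,10R)-3-(tert-butyldimethylsilyloxy)drima-6,8(12)-dien-11-ol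
Conditions: i-Bu2AlH (2.5 equiv), CH2Cl2, −78 to 0 °C; Rochelle salt
Reagents that add atoms: none
Why: Hydride reduction of the ester with a non-basic aluminium hydride should give the primary alcohol without epimerising C9 or shifting the exocyclic double bond.

**Step 12**
Reactants: 18 (3R,5S,9R,10R)-3-(tert-butyldimethylsilyloxy)drima-6,8(12)-dien-11-ol; 19 7-hydroxy-2H-chromen-2-one (umbelliferone)
Product: 20 7-{[(3R,5S,9R,10R)-3-(tert-butyldimethylsilyloxy)drima-6,8(12)-dien-11-yl]oxy}-2H-chromen-2-one
Conditions: PPh3, DIAD, THF, 0 °C to rt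
Reagents that add atoms: none
Why: Mitsunobu etherification of a primary alcohol with an acidic phenol forms the C11–O–aryl bond at a carbon that is not a stereocentre.

**Step 13**
Reactants: 20 7-{[(3R,5S,9R,10R)-3-(tert-butyldimethylsilyloxy)drima-6,8(12)-dien-11-yl]oxy}-2H-chromen-2-one
Product: 21 7-{[(3R,5S,9R,10R)-3-hydroxydrima-6,8(12)-dien-11-yl]oxy}-2H-chromen-2-one
Conditions: HF·pyridine, pyridine, THF, 0 °C to rt
Reagents that add atoms: none
Why: Buffered fluoride cleavage of the silyl ether should free the 3-hydroxyl while sparing the acid-sensitive diene and the coumarin lactone.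

**Compound list**
1 | N-methoxy-N,2-dimethylpropanamide | CC(C)C(=O)N(C)OC | starting material
2 | isopropenylmagnesium bromide, CH2=C(CH3)MgBr | C=C(C)[Mg]Br | starting material
3 | 2,4-dimethylpent-1-en-3-one | C=C(C)C(=O)C(C)C | intermediate
4 | acetaldehyde | CC=O | starting material
5 | 4,6-dimethyl-5-oxoheptanal (not isolated) | O=CCCC(C)C(=O)C(C)C | intermediate
6 | rac-3-hydroxy-2,2,6-trimethylcyclohexan-1-one (cis/trans mixture) | CC1CCC(O)C(C)(C)C1=O | intermediate
7 | 2,2,4-trimethylcyclohexane-1,3-dione (racemic) | CC1CCC(=O)C(C)(C)C1=O | intermediate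
8 | (3R)-3-hydroxy-2,2,6-trimethylcyclohexan-1-one (both C6 epimers) | CC1CC[C@@H](O)C(C)(C)C1=O | intermediate
9 | (3R)-3-(tert-butyldimethylsilyloxy)-2,2,6-trimethylcyclohexan-1-one (both C6 epimers) | CC1CC[C@@H](O[Si](C)(C)C(C)(C)C)C(C)(C)C1=O | intermediate
10 | (5R)-5-(tert-butyldimethylsilyloxy)-2,6,6-trimethylcyclohex-1-en-1-yl trifluoromethanesulfonate | CC1=C(OS(=O)(=O)C(F)(F)F)C(C)(C)[C@H](O[Si](C)(C)C(C)(C)C)CC1 | intermediate
11 | tributyl(1-ethoxyvinyl)stannane | CCCC[Sn](CCCC)(CCCC)C(=C)OCC | starting material
12 | tert-butyl{[(1R)-3-(1-ethoxyvinyl)-2,2,4-trimethylcyclohex-3-en-1-yl]oxy}dimethylsilane | C=C(OCC)C1=C(C)CC[C@@H](O[Si](C)(C)C(C)(C)C)C1(C)C | intermediate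
13 | ethyl buta-2,3-dienoate | C=C=CC(=O)OCC | starting material
14 | ethyl 3-(tert-butyldimethylsilyloxy)-6-ethoxydrima-5,8(12)-dien-11-oate, enol ether cycloadduct (3-OSi, C10 methyl and ester on one face; not isolated) | C=C1CC(OCC)=C2C(C)(C)[C@H](O[Si](C)(C)C(C)(C)C)CC[C@@]2(C)[C@@H]1C(=O)OCC | intermediate
15 | ethyl (3R,5S,9R,10R)-3-(tert-butyldimethylsilyloxy)-6-oxodrim-8(12)-en-11-oate | C=C1CC(=O)[C@@H]2C(C)(C)[C@H](O[Si](C)(C)C(C)(C)C)CC[C@@]2(C)[C@@H]1C(=O)OCC | intermediate
16 | ethyl (3R,5S,9R,10R)-3-(tert-butyldimethylsilyloxy)-6-(trifluoromethanesulfonyloxy)drima-6,8(12)-dien-11-oate | C=C1C=C(OS(=O)(=O)C(F)(F)F)[C@@H]2C(C)(C)[C@H](O[Si](C)(C)C(C)(C)C)CC[C@@]2(C)[C@@H]1C(=O)OCC | intermediate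
17 | ethyl (3R,5S,9R,10R)-3-(tert-butyldimethylsilyloxy)drima-6,8(12)-dien-11-oate | C=C1C=C[C@@H]2C(C)(C)[C@H](O[Si](C)(C)C(C)(C)C)CC[C@@]2(C)[C@@H]1C(=O)OCC | intermediate
18 | (3R,5S,9R,10R)-3-(tert-butyldimethylsilyloxy)drima-6,8(12)-dien-11-ol | C=C1C=C[C@@H]2C(C)(C)[C@H](O[Si](C)(C)C(C)(C)C)CC[C@@]2(C)[C@@H]1CO | intermediate
19 | 7-hydroxy-2H-chromen-2-one (umbelliferone) | O=c1ccc2ccc(O)cc2o1 | starting material
20 | 7-{[(3R,5S,9R,10R)-3-(tert-butyldimethylsilyloxy)drima-6,8(12)-dien-11-yl]oxy}-2H-chromen-2-one | C=C1C=C[C@@H]2C(C)(C)[C@H](O[Si](C)(C)C(C)(C)C)CC[C@@]2(C)[C@@H]1COc1ccc2ccc(=O)oc2c1 | intermediate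
21 | 7-{[(3R,5S,9R,10R)-3-hydroxydrima-6,8(12)-dien-11-yl]oxy}-2H-chromen-2-one | C=C1C=C[C@@H]2C(C)(C)[C@H](O)CC[C@@]2(C)[C@@H]1COc1ccc2ccc(=O)oc2c1 | target

**Step count**
Total steps: 13. Longest linear sequence: 13 steps (1 to 21).

**Steps most likely to fail**

Step 8. The cycloaddition onto the fully substituted, twisted diene terminus may be slow, and neither the face of attack at C10 nor the exo placement of the ester at C9 is enforced by more than the ring-A conformation, so poor facial and endo/exo selectivity is possible. The fallback sets out from 12. Mild acid (oxalic acid, wet CH2Cl2) hydrolyses the enol ether to the methyl ketone 1-[(5R)-5-(tert-butyldimethylsilyloxy)-2,6,6-trimethylcyclohex-1-en-1-yl]ethan-1-one F2. LiN(i-Pr)2 (THF, −78 °C) then forms the kinetic enolate at the acetyl methyl group (C7), which adds to the central carbon of 13. The ester dienolate so formed closes ring B by intramolecular Michael addition at C10, a sequential double Michael annulation of the kind known for 1-acetylcyclohexenes and acrylates. This closure is stepwise, needs no planar s-cis diene, and passes through a chair-like arrangement that should place the ester equatorial. Protonation of the ketone enolate returns the route at 15.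

Step 2. Self-aldolisation and oligomerisation of acetaldehyde may outrun the cross-Michael addition. The fallback sets out from 3. An inverse-electron-demand hetero-Diels–Alder reaction with ethyl vinyl ether (neat, sealed tube, 160 °C, hydroquinone) gives 2-ethoxy-5-methyl-6-(propan-2-yl)-3,4-dihydro-2H-pyran F1, in which the C1–C2 bond is already made. Aqueous acid (1 M HCl, THF) then unmasks keto aldehyde 5, and the same acid promotes the aldol closure through the ketone enol, so the route is rejoined at 6.

Step 9. Enolisation may be unselective between C5 and C7, or the exocyclic double bond may slip into conjugation with the ketone before triflation. The fallback sets out from 15. NaBH4 (MeOH, 0 °C) should reduce only the ketone, with hydride arriving opposite the axial C4 and C10 methyl groups, to give the axial alcohol ethyl (3R,5S,6S,9R,10R)-3-(tert-butyldimethylsilyloxy)-6-hydroxydrim-8(12)-en-11-oate F3. The Burgess reagent (benzene, 50 °C) then removes water by syn elimination; the only syn hydrogen is the allylic one on C7, so the conjugated diene should form and the route is rejoined at 17.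

**Further compounds**
F1 | step 2 | 2-ethoxy-5-methyl-6-(propan-2-yl)-3,4-dihydro-2H-pyran | CCOC1CCC(C)=C(C(C)C)O1
F2 | step 8 | 1-[(5R)-5-(tert-butyldimethylsilyloxy)-2,6,6-trimethylcyclohex-1-en-1-yl]ethan-1-one | CC(=O)C1=C(C)CC[C@@H](O[Si](C)(C)C(C)(C)C)C1(C)C
F3 | step 9 | ethyl (3R,5S,6S,9R,10R)-3-(tert-butyldimethylsilyloxy)-6-hydroxydrim-8(12)-en-11-oate | C=C1C[C@H](O)[C@@H]2C(C)(C)[C@H](O[Si](C)(C)C(C)(C)C)CC[C@@]2(C)[C@@H]1C(=O)OCC
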